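**Retrosynthetic overview**
1. The target is a centrosymmetric, achiral triaryl diether. Central ring B (a 2,5-dibromo-3,6-dioxyhydroquinone) carries two identical 2,3,5-tribromo-4-hydroxyphenyl groups (rings A and C).
2. Last disconnection: the ring B hydroquinone goes back to its p-quinone. The two ring B hydroxyls therefore stay masked as C=O while the ethers are made.
3. Key disconnection (new step): both O–C(ring A/C) bonds are cut at once. This gives bromanilic acid (ring B, O–H donor) and two molecules of a tribromo-p-quinone diazide (rings A/C as quinoid carbene). The nitrogen-bearing carbon fixes which oxygen of each outer ring becomes the ether, so no protecting group is needed.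
4. Quinone diazide ⇒ 4-amino-2,3,6-tribromophenol ⇒ 2,3,6-tribromo-4-nitrophenol ⇒ 3-bromo-4-nitrophenol, where all directing effects converge.
5. Ring order: no ring is built, since all three carbocycles are bought. Rings A/C are functionalised first (steps 1 to 3), joined to ring B in step 4, and ring B is aromatised in step 5.

Assumption: the SMILES holds no stereocentre and no stereogenic double bond. Each diaryl ether axis has only three ortho substituents and rotates freely, so the target is achiral and there is no enantiomer to select.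

**Route**

Step 1
Reactants: 1 3-bromo-4-nitrophenol
Product: 3 2,3,6-tribromo-4-nitrophenol, via 2,5-dibromo-4-nitrophenol 2 (not isolated)
Conditions: Br2 (2.4 equiv), AcOH, rt then 85 °C, 3 h; water, filter
Reagents that add atoms: bromine, BrBr
Why: Electrophilic aromatic bromination in which OH (ortho), NO2 (meta) and the ring bromine (ortho/para) all direct to C6 and then to C2, while C5 stays deactivated; no stereocentre is formed.

Step 2
Reactants: 3 2,3,6-tribromo-4-nitrophenol
Product: 4 4-amino-2,3,6-tribromophenol
Conditions: Fe powder (4 equiv), AcOH/EtOH 1:1, 60 °C, 1 h, N2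
Reagents that add atoms: none
Why: Béchamp-type dissolving-metal nitro reduction, in which electron transfer to NO2 is far faster than C–Br cleavage, so the three aryl bromides survive; no stereocentre is formed.

Step 3
Reactants: 4 4-amino-2,3,6-tribromophenol
Product: 6 2,3,6-tribromo-4-diazocyclohexa-2,5-dien-1-one, via diazonium hydrogen sulfate 5 (not isolated)
Conditions: NaNO2 (1.1 equiv), H2SO4, AcOH/H2O, 0–5 °C, dark; then ice-water, filter
Reagents that add atoms: sodium nitrite, [Na+].[O-]N=O
Why: Classical diazotisation in a chloride-free acid gives a 4-hydroxyarenediazonium ion that three bromines and the diazonio group make strongly acidic, so on dilution it loses its proton and the neutral p-quinone diazide precipitates; no stereocentre is formed.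

Step 4
Reactants: 6 2,3,6-tribromo-4-diazocyclohexa-2,5-dien-1-one (2.1 equiv); 7 bromanilic acid (2,5-dibromo-3,6-dihydroxy-1,4-benzoquinone, dried)
Product: 10 2,5-dibromo-3,6-bis(2,3,5-tribromo-4-hydroxyphenoxy)-1,4-benzoquinone, via rhodium quinoid carbene 8 (not isolated), via monoaryl ether 9 (not isolated)
Conditions: Rh2(esp)2 (2 mol %; esp = 3,3'-(1,3-phenylene)bis(2,2-dimethylpropanoate)), 2,6-di-tert-butylpyridine (0.5 equiv), 4 Å MS, DCE/EtOAc 4:1, 60 °C, dark, 6 added over 6 h
Reagents that add atoms: none
Why: Proposed new method: twofold dirhodium-catalysed O–H insertion of a p-quinone diazide into the vinylogous-acid O–H bonds of an anilic acid; Rh2(esp)2 expels N2 from 6 to give the strongly electrophilic quinoid carbene 8, its carbene carbon (flanked by H and Br) is attacked by an oxygen of hydrogen bromanilate, rhodium leaves as the outer ring aromatises to a phenoxide, proton transfer gives the 4-hydroxyaryl ether 9, and the same sequence at the remaining O–H gives 10; chemoselectivity is gated by acidity, because 2,6-di-tert-butylpyridine (too hindered to bind rhodium or the carbene) ionises only the anilic O–H groups (pKa about 1 to 3) and hardly the 2,6-dibromophenol O–H of the products (pKa about 6), slow addition keeps 6 from arylating itself, and the second arylation should take the oxygen next to C=O rather than the carbonyl oxygen crowded by the first aryloxy group, which gives the more stable p-quinone; the closest known reaction types are dirhodium-carbene O–H insertion of diazo compounds into carboxylic acids and phenols and metal quinoid-carbene X–H arylation by quinone diazides, neither shown on a hydroxyquinone O–H; no stereocentre is formed.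

Step 5
Reactants: 10 2,5-dibromo-3,6-bis(2,3,5-tribromo-4-hydroxyphenoxy)-1,4-benzoquinone
Product: 11 2,5-dibromo-3,6-bis(2,3,5-tribromo-4-hydroxyphenoxy)benzene-1,4-diol (target)
Conditions: Na2S2O4 (3 equiv), EtOAc/H2O, rt, 15 min, N2
Reagents that add atoms: none
Why: Quinone-to-hydroquinone reduction by dithionite (two electrons, two protons) is very fast in a two-phase system, leaves aryl bromides, diaryl ethers and phenols untouched, and turns the labile vinylogous aryl ester into a stable aromatic diether; no stereocentre is formed.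

**Compound list**
1 | 3-bromo-4-nitrophenol | Oc1ccc([N+](=O)[O-])c(Br)c1 | starting material
2 | 2,5-dibromo-4-nitrophenol | Oc1cc(Br)c([N+](=O)[O-])cc1Br | intermediate
3 | 2,3,6-tribromo-4-nitrophenol | Oc1c(Br)c(Br)c([N+](=O)[O-])cc1Br | intermediate
4 | 4-amino-2,3,6-tribromophenol | Nc1cc(Br)c(O)c(Br)c1Br | intermediate
5 | 2,3,5-tribromo-4-hydroxybenzenediazonium hydrogen sulfate | Oc1c(Br)cc([N+]#N)c(Br)c1Br.OS(=O)(=O)[O-] | intermediate
6 | 2,3,6-tribromo-4-diazocyclohexa-2,5-dien-1-one | O=C1C(Br)=CC(=[N+]=[N-])C(Br)=C1Br | intermediate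
7 | bromanilic acid (2,5-dibromo-3,6-dihydroxy-1,4-benzoquinone) | O=C1C(O)=C(Br)C(=O)C(O)=C1Br | starting material
8 | Rh2(esp)2-bound 2,3,5-tribromo-4-oxocyclohexa-2,5-dien-1-ylidene (quinoid carbene on one rhodium atom of the catalyst) | O=C1C(Br)=CC(=[Rh+2][Rh+2])C(Br)=C1Br.[O-]C(=O)C(C)(C)Cc1cccc(CC(C)(C)C([O-])=O)c1.[O-]C(=O)C(C)(C)Cc1cccc(CC(C)(C)C([O-])=O)c1 | intermediate
9 | 2,5-dibromo-3-hydroxy-6-(2,3,5-tribromo-4-hydroxyphenoxy)-1,4-benzoquinone | O=C1C(O)=C(Br)C(=O)C(Oc2cc(Br)c(O)c(Br)c2Br)=C1Br | intermediate
10 | 2,5-dibromo-3,6-bis(2,3,5-tribromo-4-hydroxyphenoxy)-1,4-benzoquinone | O=C1C(Oc2cc(Br)c(O)c(Br)c2Br)=C(Br)C(=O)C(Oc3cc(Br)c(O)c(Br)c3Br)=C1Br | intermediate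
11 | 2,5-dibromo-3,6-bis(2,3,5-tribromo-4-hydroxyphenoxy)benzene-1,4-diol (achiral) | Oc1c(Br)cc(Oc2c(O)c(Br)c(Oc3cc(Br)c(O)c(Br)c3Br)c(O)c2Br)c(Br)c1Br | target

**Total step count:** 5.
**Longest linear sequence:** 5 steps (1 → 3 → 4 → 6 → 10 → 11); 7 is bought.

**The three steps most likely to fail**

**Risk 1, step 4 (the proposed new step).**
- The chelating bromanilate may slow the catalyst.
- The carbene may arylate the product phenols or the oxygen of 6, which would give oligo(phenylene oxide)s.
- The second insertion may take the carbonyl oxygen and give the ortho-quinone isomer.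

The fallback uses only known chemistry, sets out from 3 and comes back to the route at 11. O-Methylation of 3 (MeI, K2CO3, DMF, 40 °C) gives 2,3,6-tribromo-4-nitroanisole F1. Fe/AcOH reduction then gives 2,3,5-tribromo-4-methoxyaniline F2. Diazotisation (NaNO2, H2SO4, 0 °C) gives 2,3,5-tribromo-4-methoxybenzenediazonium hydrogen sulfate F3. Hydroxy-dediazoniation of this salt (Cu2O, Cu(NO3)2, water, rt) gives 2,3,5-tribromo-4-methoxyphenol F4. Two equivalents of F4 react with bought bromanil (tetrabromo-1,4-benzoquinone, O=C1C(Br)=C(Br)C(=O)C(Br)=C1Br) and K2CO3 in MeCN. This is the classical phenoxide addition–elimination on a tetrahaloquinone, and it runs 2,5-selectively because the first aryloxy group deactivates the carbonyl it is conjugated to. The product is 2,5-dibromo-3,6-bis(2,3,5-tribromo-4-methoxyphenoxy)-1,4-benzoquinone F5. Na2S2O4 reduces it to 2,5-dibromo-3,6-bis(2,3,5-tribromo-4-methoxyphenoxy)benzene-1,4-diol F6. BBr3 (CH2Cl2, −78 °C to rt) then cleaves both methyl ethers to give 11.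

**Risk 2, step 3.**
- The bromine ortho to the diazonio group is activated toward displacement by water.
- The quinone diazide 6 is light-sensitive and energetic, so it is kept cold, dark and on a small scale.

The fallback avoids diazotisation, sets out from 4 and comes back at 6. Oxidation of 4 with aqueous FeCl3 proceeds through the quinone imine, which hydrolyses to 2,3,5-tribromo-1,4-benzoquinone F7. Condensation with tosylhydrazide (MeOH, cat. HCl, 0 °C) takes place at the less hindered carbonyl, the one flanked by C–H. This gives (E)-N'-(2,3,5-tribromo-4-oxocyclohexa-2,5-dien-1-ylidene)-4-methylbenzenesulfonohydrazide F8. Filtration through basic alumina eliminates the sulfinate (Bamford–Stevens-type) and gives 6.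

**Risk 3, step 5.**
- Water or hydrogen sulfite may displace aryloxy or bromide from 10 before it is reduced.
- The tetraphenol 11 is hard to purify and oxidises in air at high pH.

The fallback traps the reduced form as a robust ester, sets out from 10 and comes back at 11. Reductive acetylation (Zn dust, Ac2O, NaOAc, rt) gives 2,5-dibromo-3,6-bis(4-acetoxy-2,3,5-tribromophenoxy)-1,4-phenylene diacetate F9, which can be chromatographed or crystallised. Acidic methanolysis (HCl, MeOH, 40 °C, N2) then releases 11.

**Further compounds**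
F1 | step 4 | 2,3,6-tribromo-4-nitroanisole | COc1c(Br)c(Br)c([N+](=O)[O-])cc1Br
F2 | step 4 | 2,3,5-tribromo-4-methoxyaniline | COc1c(Br)c(Br)c(N)cc1Br
F3 | step 4 | 2,3,5-tribromo-4-methoxybenzenediazonium hydrogen sulfate | COc1c(Br)c(Br)c([N+]#N)cc1Br.OS(=O)(=O)[O-]
F4 | step 4 | 2,3,5-tribromo-4-methoxyphenol | COc1c(Br)c(Br)c(O)cc1Br
F5 | step 4 | 2,5-dibromo-3,6-bis(2,3,5-tribromo-4-methoxyphenoxy)-1,4-benzoquinone | O=C1C(Oc2cc(Br)c(OC)c(Br)c2Br)=C(Br)C(=O)C(Oc3cc(Br)c(OC)c(Br)c3Br)=C1Br
F6 | step 4 | 2,5-dibromo-3,6-bis(2,3,5-tribromo-4-methoxyphenoxy)benzene-1,4-diol | COc1c(Br)cc(Oc2c(O)c(Br)c(Oc3cc(Br)c(OC)c(Br)c3Br)c(O)c2Br)c(Br)c1Br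
F7 | step 3 | 2,3,5-tribromo-1,4-benzoquinone | O=C1C=C(Br)C(=O)C(Br)=C1Br
F8 | step 3 | (E)-N'-(2,3,5-tribromo-4-oxocyclohexa-2,5-dien-1-ylidene)-4-methylbenzenesulfonohydrazide | O=C1C(Br)=C/C(=N\NS(=O)(=O)c2ccc(C)cc2)C(Br)=C1Br
F9 | step 5 | 2,5-dibromo-3,6-bis(4-acetoxy-2,3,5-tribromophenoxy)-1,4-phenylene diacetate | CC(=O)Oc1c(Oc2cc(Br)c(OC(C)=O)c(Br)c2Br)c(Br)c(OC(C)=O)c(Oc3cc(Br)c(OC(C)=O)c(Br)c3Br)c1Br
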